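**Retrosynthetic overview**
- Robustol is reached by O-demethylation of its tri-O-methyl ether.
- Key disconnection: the diaryl ether C–O bond between the phenolic oxygen of ring A and the ring B carbon flanked by its two oxygens. It is closed last, as the 22-membered ring, by oxidative C–O coupling of an aryl(aryloxy)cuprate.
- The open precursor is a monophenol made by single O-demethylation of symmetric 1,14-bis(3,5-dimethoxyphenyl)tetradecane.
- The symmetric tetraether comes from double copper-catalysed sp3–sp3 coupling of two molecules of 3,5-dimethoxybenzyl Grignard reagent with one molecule of 1,12-dibromododecane.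
- Ring order: both benzene rings are bought; the only ring formed is the macrocycle (step 3).

Assumption: robustol has no stereocentre and its 22-membered ring is too large for stable planar chirality, so it is achiral and no enantiocontrol is needed.

Step 1
Reactants: 1 3,5-dimethoxybenzyl chloride (2.5 equiv in total, two molecules incorporated); 2 1,12-dibromododecane (1.0 equiv)
Product: 4 1,14-bis(3,5-dimethoxyphenyl)tetradecane, via 3,5-dimethoxybenzylmagnesium chloride 3 (not isolated)
Conditions: 1 (2.5 equiv), Mg, THF, 0 °C; then 2 (1.0 equiv), Li2CuCl4 (5 mol %), THF, –10 °C → rt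
Reagents that add atoms: second molecule of 3,5-dimethoxybenzyl chloride 1 (converted into Grignard reagent 3 like the first) COc1cc(CCl)cc(OC)c1
Why: Benzylic Grignard reagents couple with unhindered primary alkyl bromides under Li2CuCl4 catalysis (Kochi copper-catalysed sp3–sp3 Grignard cross-coupling), so each C–Br end of 2 is alkylated by one molecule of 3, and the two benzylic carbons plus the twelve carbons of 2 give the (CH2)14 tether, with no stereocentre formed.

Step 2
Reactants: 4 1,14-bis(3,5-dimethoxyphenyl)tetradecane
Product: 5 3-[14-(3,5-dimethoxyphenyl)tetradecyl]-5-methoxyphenol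
Conditions: NaSEt (1.1 equiv), DMF, 150 °C; aq HCl work-up
Reagents that add atoms: none
Why: Thiolate SN2 O-demethylation of aryl methyl ethers stops at one methoxy group per ring because the phenoxide formed deactivates that ring, so about one equivalent of NaSEt gives monophenol 5 as the main product of a statistical distribution over the two independent rings (about 45 % per pass expected), separable by polarity from recovered 4, which is recycled.

Step 3
Reactants: 5 3-[14-(3,5-dimethoxyphenyl)tetradecyl]-5-methoxyphenol
Product: 8 robustol tri-O-methyl ether (22-membered diaryl ether macrocycle), via aryllithium lithium phenoxide 6 (not isolated), via macrocyclic lithium aryl(aryloxy)cuprate 7 (not isolated)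
Conditions: n-BuLi (2.2 equiv), THF, 0 °C → rt; CuCl·2LiCl (1.1 equiv), THF, –50 °C, dilute to 1 mM; chloranil (1.3 equiv), –78 → –40 °C; aq NH4Cl
Reagents that add atoms: none
Why: Proposed new method: intramolecular oxidative C–O coupling of a lithium aryl(aryloxy)cuprate, in which n-BuLi deprotonates the phenol and then lithiates ring B only at the carbon between its two methoxy groups (directed ortho-metalation; the phenoxide ring A is deactivated), transmetalation to CuCl places the aryl and the tethered aryloxide on one monovalent copper centre as a reversibly formed 22-membered cupracycle at 1 mM, and two-electron oxidation by chloranil gives a trivalent copper aryl aryloxide whose C–O reductive elimination should outrun aryl–aryl coupling (which would need a tetra-ortho-substituted biaryl); the closest known reaction types are the chloranil-mediated oxidative amination of lithium amidocuprates and the C–O reductive elimination of Chan–Lam etherification, neither shown for tethered aryloxides or for macrocyclisation.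

Step 4
Reactants: 8 robustol tri-O-methyl ether
Product: 9 robustol
Conditions: BBr3 (6 equiv), CH2Cl2, –78 °C → rt; then H2O
Reagents that add atoms: none
Why: BBr3 cleaves the three aryl methyl ethers by Lewis acid complexation and bromide SN2 attack at methyl (BBr3 ether demethylation), while the diaryl ether has no sp3 carbon to attack and the saturated chain is inert.

**Compound list**
1 | 3,5-dimethoxybenzyl chloride | COc1cc(CCl)cc(OC)c1 | starting material
2 | 1,12-dibromododecane | BrCCCCCCCCCCCCBr | starting material
3 | 3,5-dimethoxybenzylmagnesium chloride (formed in the flask) | COc1cc(C[Mg]Cl)cc(OC)c1 | intermediate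
4 | 1,14-bis(3,5-dimethoxyphenyl)tetradecane | COc1cc(CCCCCCCCCCCCCCc2cc(OC)cc(OC)c2)cc(OC)c1 | intermediate
5 | 3-[14-(3,5-dimethoxyphenyl)tetradecyl]-5-methoxyphenol | COc1cc(O)cc(CCCCCCCCCCCCCCc2cc(OC)cc(OC)c2)c1 | intermediate
6 | lithium 3-[14-(4-lithio-3,5-dimethoxyphenyl)tetradecyl]-5-methoxyphenoxide (formed in the flask) | [Li]Oc1cc(OC)cc(CCCCCCCCCCCCCCc2cc(OC)c([Li])c(OC)c2)c1 | intermediate
7 | macrocyclic lithium aryl(aryloxy)cuprate: monovalent copper bonded to the ring B carbon between the two methoxy groups and to the ring A phenoxide oxygen (formed in the flask) | COc1cc2cc(c1)O[Cu-]c1c(OC)cc(cc1OC)CCCCCCCCCCCCCC2.[Li+] | intermediate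
8 | robustol tri-O-methyl ether: ring A (3-methoxy-5-alkylphenyl) oxygen bonded to C-4 of ring B (3,5-dimethoxy-1-alkylphenyl), rings also joined by an unbranched (CH2)14 chain; achiral | COc1cc2cc(c1)Oc1c(OC)cc(cc1OC)CCCCCCCCCCCCCC2 | intermediate
9 | robustol (achiral) | Oc1cc2cc(c1)Oc1c(O)cc(cc1O)CCCCCCCCCCCCCC2 | target

**Step count and risks**
Total step count: 4. Longest linear sequence: 4 steps (1 and 2 → 4 → 5 → 8 → 9).

Steps most likely to fail:

Step 3 (the proposed new macrocyclisation) is the most uncertain: the cuprate may aggregate and give oligomers, or chloranil may attack the phenoxide. The fallback uses known chemistry and sets out from 5. Lithiation exactly as in step 3 (n-BuLi, THF, 0 °C) followed by a quench with 1,2-diiodoethane at –78 °C, which iodinates the aryllithium but not the phenoxide ring, gives 3-[14-(4-iodo-3,5-dimethoxyphenyl)tetradecyl]-5-methoxyphenol F1. A catalytic Ullmann diaryl ether macrocyclisation (CuI 20 mol %, picolinic acid 40 mol %, K3PO4, DMSO, 90 °C, syringe-pump addition to 2 mM) then closes the ring. This comes back to the route at 8.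

Step 2 is capped near 50 % per pass by statistics. The fallback builds the two ends one after the other and sets out from 2 and 3. Grignard reagent 3 is added to a fivefold excess of 2 with Li2CuCl4 to give 1-(13-bromotridecyl)-3,5-dimethoxybenzene F2, and the excess 2 is recovered. PPh3 in refluxing MeCN converts it into [13-(3,5-dimethoxyphenyl)tridecyl]triphenylphosphonium bromide F3. Its ylide (NaN(SiMe3)2, THF) undergoes Wittig olefination with the sodium phenoxide of 3-hydroxy-5-methoxybenzaldehyde F4 to give 3-[14-(3,5-dimethoxyphenyl)tetradec-1-en-1-yl]-5-methoxyphenol F5 as an E/Z mixture. Hydrogenation (H2, Pd/C, EtOAc) comes back to the route at 5.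

Step 1 can suffer from Wurtz homocoupling of the benzylic Grignard reagent and from incomplete double coupling. The fallback replaces the Grignard coupling with olefination and sets out from 2. Heating 2 with two equivalents of PPh3 (DMF, 120 °C) gives dodecane-1,12-diylbis(triphenylphosphonium) dibromide F6. Its bis-ylide (NaN(SiMe3)2, THF) is condensed with two equivalents of 3,5-dimethoxybenzaldehyde F7 in a double Wittig reaction to give 1,14-bis(3,5-dimethoxyphenyl)tetradeca-1,13-diene F8 as a mixture of alkene isomers. Hydrogenation (H2, Pd/C, EtOAc) comes back to the route at 4.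

**Further compounds**
F1 | step 3 | 3-[14-(4-iodo-3,5-dimethoxyphenyl)tetradecyl]-5-methoxyphenol | COc1cc(O)cc(CCCCCCCCCCCCCCc2cc(OC)c(I)c(OC)c2)c1
F2 | step 2 | 1-(13-bromotridecyl)-3,5-dimethoxybenzene | COc1cc(CCCCCCCCCCCCCBr)cc(OC)c1
F3 | step 2 | [13-(3,5-dimethoxyphenyl)tridecyl]triphenylphosphonium bromide | [Br-].COc1cc(CCCCCCCCCCCCC[P+](c2ccccc2)(c2ccccc2)c2ccccc2)cc(OC)c1
F4 | step 2 | 3-hydroxy-5-methoxybenzaldehyde | COc1cc(O)cc(C=O)c1
F5 | step 2 | 3-[14-(3,5-dimethoxyphenyl)tetradec-1-en-1-yl]-5-methoxyphenol (E/Z mixture, geometry not drawn) | COc1cc(O)cc(C=CCCCCCCCCCCCCc2cc(OC)cc(OC)c2)c1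
F6 | step 1 | dodecane-1,12-diylbis(triphenylphosphonium) dibromide | [Br-].[Br-].c1ccccc1[P+](c1ccccc1)(c1ccccc1)CCCCCCCCCCCC[P+](c1ccccc1)(c1ccccc1)c1ccccc1
F7 | step 1 | 3,5-dimethoxybenzaldehyde | COc1cc(C=O)cc(OC)c1
F8 | step 1 | 1,14-bis(3,5-dimethoxyphenyl)tetradeca-1,13-diene (mixture of alkene isomers, geometry not drawn) | COc1cc(C=CCCCCCCCCCCC=Cc2cc(OC)cc(OC)c2)cc(OC)c1
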